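**Plan**

Ring letters: A fulvene, B dihydropyran, C seven-membered carbocycle, D cyclohexane, E pyrrolidine, F azepanone.

- Retrosynthesis: the acetate is removed and the amine taken back to a lactam. Then both bonds that tie the fulvene to ring C are cut at once (fulvene ring CH to the quaternary C(Me), and enol-ether carbon to CH2). This opens rings C and D to a fulvene and a 3-vinyl-pyrrolinone, both held on ring F.
- What allows it: ring A with its exocyclic enol-ether carbon in ring B is the bis(enol ether) of a cyclopentenone-fused δ-lactone, i.e. a ketene-acetal fulvene. Its exocyclic carbon and the adjacent ring CH are the ends of a 6π unit. Ring E, as an unsaturated lactam carrying the vinyl group, is the matching electron-poor 4π unit.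
- Further cuts: N–CH2 of ring F (aza-Michael), hydroxy lactam from a pyrrole-2-carboxylic acid (photooxygenation), pyrrole–CH2 (Friedel–Crafts opening of an epoxy ketone), tertiary carbinol C–C bond (aldol to an α-chloro ketone), keto-lactone from cyclopentane-1,3-dione.
- Forward order: rings A and B as keto-lactone, side chain with epoxide, pyrrole, ring F, ring E as hydroxy lactam with diene, rings C and D in one operation, two reductions, desilylation, acetylation.
- Stereochemistry: (S)-2-hydroxybutanoate sets the tertiary carbinol by Felkin–Anh addition and is then oxidized away. The carbinolamine carbon comes from face-selective photooxygenation, the quaternary carbon from the tether in the cycloaddition, the ring-fusion CH from convex-face protonation, and the C-methyl centre from equilibration.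

Key step: step 17

Assumption: the configuration at the methyl-bearing carbon next to the ketone is taken to be the thermodynamically preferred one (methyl on the face of ring F turned away from ring D), so it is set by base equilibration in step 20.

**Route**

Step 1
Reactants: 1 cyclopentane-1,3-dione; 2 (tert-butyldimethylsilyloxy)acetaldehyde
Product: 4 2-[2-(tert-butyldimethylsilyloxy)ethyl]cyclopentane-1,3-dione, via alkylidene dione 3 (not isolated)
Conditions: Hantzsch ester (diethyl 2,6-dimethyl-1,4-dihydropyridine-3,5-dicarboxylate), L-proline (5 mol%), CH2Cl2, rt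
Reagents that add atoms: none
Why: Three-component reductive alkylation (Knoevenagel condensation, then transfer hydrogenation of the alkylidene dione by the Hantzsch ester) should give clean C-alkylation of the cyclic 1,3-dione.

Step 2
Reactants: 4
Product: 5 2-[2-(tert-butyldimethylsilyloxy)ethyl]-3-oxocyclopent-1-en-1-yl trifluoromethanesulfonate
Conditions: Tf2O, Et3N, CH2Cl2, −78 °C
Reagents that add atoms: trifluoromethanesulfonic anhydride, O=S(=O)(OS(=O)(=O)C(F)(F)F)C(F)(F)F
Why: O-sulfonylation of the vinylogous acid should give the enol triflate, and the dione is symmetric so only one regioisomer can form.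

Step 3
Reactants: 5
Product: 6 methyl 2-[2-(tert-butyldimethylsilyloxy)ethyl]-3-oxocyclopent-1-ene-1-carboxylate
Conditions: Pd(OAc)2 (5 mol%), 1,3-bis(diphenylphosphino)propane, CO (1 atm), MeOH, Et3N, DMF, 60 °C
Reagents that add atoms: carbon monoxide, [C-]#[O+]; methanol, CO
Why: Palladium-catalysed alkoxycarbonylation of the vinyl triflate should install the carboxyl carbon that later becomes the exocyclic fulvene carbon.

Step 4
Reactants: 6
Product: 8 3,4,6,7-tetrahydrocyclopenta[c]pyran-1,5-dione, via hydroxy ester 7 (not isolated)
Conditions: HF·pyridine, THF, 0 °C to rt; then TsOH (cat.), PhMe, 60 °C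
Reagents that add atoms: none
Why: Fluoride desilylation followed by acid-catalysed transesterification (lactonization) should close the six-membered conjugated lactone of ring B.

Step 5
Reactants: 9 ethyl (S)-2-hydroxybutanoate
Product: 10 ethyl (S)-2-(tert-butyldimethylsilyloxy)butanoate
Conditions: TBSCl, imidazole, DMF, rt
Reagents that add atoms: tert-butyldimethylsilyl chloride, CC(C)(C)[Si](C)(C)Cl
Why: Standard silyl ether formation gives a bulky, non-chelating α-oxygen substituent for the later Felkin–Anh addition.

Step 6
Reactants: 10
Product: 11 (S)-1-chloro-3-(tert-butyldimethylsilyloxy)pentan-2-one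
Conditions: ICH2Cl, MeLi·LiBr, THF, −78 °C; AcOH quench at −78 °C
Reagents that add atoms: chloroiodomethane, ClCI
Why: Homologation of the ester with chloromethyllithium (the tetrahedral adduct is stable at −78 °C) should give the α-chloro ketone without touching the stereocentre.

Step 7
Reactants: 8; 11
Product: 13 silyloxy epoxide, via lithium aldolate 12 (not isolated)
Conditions: LiN(iPr)2, THF, −78 °C; then 11, −78 to −20 °C; pH 7 buffer
Reagents that add atoms: none
Why: The kinetic α′-enolate of the enone should add to the α-chloro ketone in an aldol reaction under polar Felkin–Anh control (attack anti to the silyloxy group, which sets the future tertiary carbinol), and the chlorohydrin alkoxide closes to the epoxide in a Darzens-type displacement.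

Step 8
Reactants: 13
Product: 14 epoxy alcohol
Conditions: Bu4NF, AcOH, THF, 0 °C
Reagents that add atoms: none
Why: Buffered fluoride desilylation should free the secondary alcohol without base-induced opening of the epoxide.

Step 9
Reactants: 14
Product: 15 epoxy ethyl ketone
Conditions: Dess–Martin periodinane, NaHCO3, CH2Cl2, 0 °C
Reagents that add atoms: none
Why: Dess–Martin oxidation removes the now superfluous carbinol stereocentre and makes an α,β-epoxy ketone, whose carbonyl directs nucleophiles to the CH2 terminus.

Step 10
Reactants: 16 4-methyl-1H-pyrrole-2-carboxylic acid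
Product: 17 allyl 4-methyl-1H-pyrrole-2-carboxylate
Conditions: allyl bromide, KHCO3, DMF, rt
Reagents that add atoms: allyl bromide, C=CCBr
Why: Carboxylate O-alkylation gives an ester that blocks one α-position, acidifies the N–H and can later be removed under neutral conditions.

Step 11
Reactants: 15; 17
Product: 18 pyrrolylmethyl hydroxy ketone
Conditions: Sc(OTf)3 (10 mol%), (CF3)2CHOH, 40 °C
Reagents that add atoms: none
Why: Friedel–Crafts alkylation of the pyrrole at its only free α-position should open the epoxide at the CH2 terminus (the adjacent ketone disfavours ionization at the tertiary carbon) and unveil the tertiary carbinol with retention.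

Step 12
Reactants: 18
Product: 19 bromopyrrole
Conditions: NBS, THF, −78 to 0 °C
Reagents that add atoms: N-bromosuccinimide, O=C1CCC(=O)N1Br
Why: Electrophilic bromination at the only remaining pyrrole position installs the handle for the vinyl group and blocks that carbon in the next step.

Step 13
Reactants: 19
Product: 21 bicyclic pyrrole with ring F, via isopropenyl ketone 20 (not isolated)
Conditions: (CH2O)n, iPr2NH·CF3CO2H, THF, 65 °C; then K2CO3, MeCN, rt
Reagents that add atoms: formaldehyde (as paraformaldehyde), C=O
Why: α-Methylenation of the ethyl ketone (Mannich reaction and elimination; the ring ketone has no α-CH2) and then intramolecular aza-Michael addition of the acidic pyrrole N–H (7-endo-trig) should close ring F; the new C-methyl centre forms as an epimerizable mixture.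

Step 14
Reactants: 21
Product: 22 pyrrole-2-carboxylic acid
Conditions: Pd(PPh3)4 (5 mol%), morpholine, THF, rt
Reagents that add atoms: none
Why: Palladium-catalysed allyl transfer to morpholine (Tsuji–Trost deallylation) frees the acid under neutral conditions that spare the lactone and the α-ketol.

Step 15
Reactants: 22
Product: 24 bromo hydroxy lactam, via pyrrole endoperoxide 23 (not isolated)
Conditions: O2, rose bengal, visible light, MeCN–H2O, 0 °C
Reagents that add atoms: dioxygen, O=O
Why: Dye-sensitized photooxygenation adds singlet oxygen across the pyrrole α-carbons and the endoperoxide fragments with loss of CO2 to the 5-hydroxy-3-pyrrolin-2-one; addition syn to the tertiary hydroxyl (hydrogen bonding) and anti to the bulky keto-lactone substituent should place the new hydroxyl cis to the existing one on ring F.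

Step 16
Reactants: 24
Product: 25 vinyl hydroxy lactam (diene)
Conditions: tributyl(vinyl)stannane, Pd2(dba)3, AsPh3, NMP, 50 °C
Reagents that add atoms: tributyl(vinyl)stannane, C=C[Sn](CCCC)(CCCC)CCCC
Why: Stille coupling of the α-bromo unsaturated lactam installs the vinyl group and completes the electron-poor diene.

Step 17
Reactants: 25
Product: 28 hexacyclic silyloxyfulvene, via persilylated fulvene 26 (not isolated), via ketal cycloadduct 27 (not isolated)
Conditions: TBSOTf (7 equiv), Et3N (10 equiv), CH2Cl2, −78 °C to rt; then PhMe, 90 °C
Reagents that add atoms: tert-butyldimethylsilyl trifluoromethanesulfonate, CC(C)(C)[Si](C)(C)OS(=O)(=O)C(F)(F)F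
Why: Soft enolization silylates the two tertiary hydroxyls and the azepanone and turns the cyclopentenone-fused lactone into the electron-rich ketene-acetal fulvene 26, whose 6π array (exocyclic dioxy carbon, the ring carbon that carries it, the adjacent ring CH) adds on heating across the termini of the electron-poor 3-vinyl-pyrrolinone diene in a suprafacial, exo [6+4] cycloaddition; ketal 27 then ionizes and loses the ring proton (net loss of tert-butyldimethylsilanol) to restore a fulvene. The closest known reactions are the [6+4] cycloadditions of the ketene-acetal fulvene 2-cyclopentadienylidene-1,3-dioxolane with electron-poor dienes such as 2-pyranones and the intramolecular fulvene–diene [6+4] cycloadditions. Ring D closes in a 6-endo-trig sense (fulvene CH onto the methyl-bearing diene terminus, both held on ring F), and ring C is the seven-membered ring of the [6+4] mode itself (vinyl CH2 onto the exocyclic carbon). The only new stereocentre that survives, the quaternary methyl carbon, is set by the tether: the fulvene can reach only the pyrrolinone face that bears the ring-F CH2, anti to the silyloxy group of the carbinolamine carbon fixed in step 15. Periselectivity over [4+2] modes and over closure at the lactam α-carbon is needed; ring F holds the two π systems 1,3-cis so that only the [6+4] termini are in reach, the polarity is matched (nucleophilic fulvene CH to the β-carbon of the unsaturated lactam, terminal CH2 to the dioxy carbon, as in a vinylogous Mukaiyama closure if the process is stepwise), and closure at the α-carbon would join three fully substituted carbons.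

Step 18
Reactants: 28
Product: 29 saturated lactam
Conditions: Cu(OAc)2 (5 mol%), 1,2-bis(diphenylphosphino)benzene, (EtO)2MeSiH, tBuOH, PhMe, rt
Reagents that add atoms: none
Why: Copper hydride conjugate reduction of the α-alkylidene lactam delivers hydride to the ring-C carbon, and protonation of the amide enolate on the convex face (that of the angular methyl) should give the cis-fused ring junction; silyl enol ethers and the fulvene are not conjugate acceptors.

Step 19
Reactants: 29
Product: 30 tertiary amine
Conditions: Zn(OAc)2 (10 mol%), (EtO)3SiH, THF, 50 °C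
Reagents that add atoms: none
Why: Zinc-catalysed hydrosilylation reduces the tertiary lactam carbonyl to CH2 while the ketone stays masked as its silyl enol ether, and the silylated carbinolamine carbon is a bridgehead of rings D and F and cannot ionize.

Step 20
Reactants: 30
Product: 32 hydroxyfulvene amino diol, via desilylated epimer mixture 31 (not isolated)
Conditions: HF·pyridine, pyridine, THF, 0 °C to rt; then K2CO3, MeOH, rt
Reagents that add atoms: none
Why: Fluoride removes the four silyl groups (two tertiary ethers, two enol ethers), and base-mediated enolization then equilibrates the α-methyl ketone to the epimer with the methyl group on the face away from ring D.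

Step 21
Reactants: 32
Product: 33 CNP0309418.1 (target)
Conditions: Ac2O, Et3N, CH2Cl2, 0 °C
Reagents that add atoms: acetic anhydride, CC(=O)OC(C)=O
Why: O-Acylation of the acidic hydroxyfulvene (the enol of the cyclopentenone tautomer) gives the enol acetate, while the two hindered tertiary hydroxyls should not react without an acyl-transfer catalyst.

**Compound list**

1 | cyclopentane-1,3-dione | O=C1CCC(=O)C1 | starting material
2 | (tert-butyldimethylsilyloxy)acetaldehyde | CC(C)(C)[Si](C)(C)OCC=O | starting material
3 | 2-[2-(tert-butyldimethylsilyloxy)ethylidene]cyclopentane-1,3-dione | O=C1CCC(=O)C1=CCO[Si](C)(C)C(C)(C)C | intermediate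
4 | 2-[2-(tert-butyldimethylsilyloxy)ethyl]cyclopentane-1,3-dione | O=C1CCC(=O)C1CCO[Si](C)(C)C(C)(C)C | intermediate
5 | 2-[2-(tert-butyldimethylsilyloxy)ethyl]-3-oxocyclopent-1-en-1-yl trifluoromethanesulfonate | O=C1CCC(OS(=O)(=O)C(F)(F)F)=C1CCO[Si](C)(C)C(C)(C)C | intermediate
6 | methyl 2-[2-(tert-butyldimethylsilyloxy)ethyl]-3-oxocyclopent-1-ene-1-carboxylate | COC(=O)C1=C(CCO[Si](C)(C)C(C)(C)C)C(=O)CC1 | intermediate
7 | methyl 2-(2-hydroxyethyl)-3-oxocyclopent-1-ene-1-carboxylate | COC(=O)C1=C(CCO)C(=O)CC1 | intermediate
8 | 3,4,6,7-tetrahydrocyclopenta[c]pyran-1,5-dione (keto-lactone of rings A and B) | O=C1CCC2=C1CCOC2=O | intermediate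
9 | ethyl (S)-2-hydroxybutanoate | CC[C@H](O)C(=O)OCC | starting material
10 | ethyl (S)-2-(tert-butyldimethylsilyloxy)butanoate | CC[C@H](O[Si](C)(C)C(C)(C)C)C(=O)OCC | intermediate
11 | (S)-1-chloro-3-(tert-butyldimethylsilyloxy)pentan-2-one | CC[C@H](O[Si](C)(C)C(C)(C)C)C(=O)CCl | intermediate
12 | lithium alkoxide of the chlorohydrin from addition of the C6 enolate of 8 to ketone 11 (new carbinol carbon as in 13; mixture at C6) | O=C1C(CC2=C1CCOC2=O)[C@]([O-])(CCl)[C@@H](O[Si](C)(C)C(C)(C)C)CC.[Li+] | intermediate
13 | 6-{2-[(S)-1-(tert-butyldimethylsilyloxy)propyl]oxiran-2-yl}-3,4,6,7-tetrahydrocyclopenta[c]pyran-1,5-dione, oxirane quaternary carbon as drawn (the later tertiary carbinol), mixture at C6 | O=C1C(CC2=C1CCOC2=O)[C@]3(CO3)[C@@H](O[Si](C)(C)C(C)(C)C)CC | intermediate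
14 | epoxy alcohol: 13 with free (S)-configured secondary hydroxyl | O=C1C(CC2=C1CCOC2=O)[C@]3(CO3)[C@@H](O)CC | intermediate
15 | epoxy ethyl ketone: 6-(2-propanoyloxiran-2-yl)-3,4,6,7-tetrahydrocyclopenta[c]pyran-1,5-dione, oxirane carbon as in 13 | O=C1C(CC2=C1CCOC2=O)[C@]3(CO3)C(=O)CC | intermediate
16 | 4-methyl-1H-pyrrole-2-carboxylic acid | Cc1c[nH]c(C(=O)O)c1 | starting material
17 | allyl 4-methyl-1H-pyrrole-2-carboxylate | Cc1c[nH]c(C(=O)OCC=C)c1 | intermediate
18 | tertiary α-hydroxy ethyl ketone carrying the keto-lactone (via C6) and a (5-allyloxycarbonyl-3-methylpyrrol-2-yl)methyl group on the carbinol carbon, carbinol as in the target | O=C1C(CC2=C1CCOC2=O)[C@](O)(Cc3[nH]c(C(=O)OCC=C)cc3C)C(=O)CC | intermediate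
19 | 18 brominated at pyrrole C4 (between the methyl-bearing carbon and the ester-bearing carbon) | O=C1C(CC2=C1CCOC2=O)[C@](O)(Cc3[nH]c(C(=O)OCC=C)c(Br)c3C)C(=O)CC | intermediate
20 | isopropenyl ketone from α-methylenation of 19 | O=C1C(CC2=C1CCOC2=O)[C@](O)(Cc3[nH]c(C(=O)OCC=C)c(Br)c3C)C(=O)C(C)=C | intermediate
21 | pyrrolo[1,2-a]azepinone (ring F closed through N–CH2): allyl ester, bromide, tertiary carbinol as in the target, mixture at the C-methyl carbon | O=C1C(CC2=C1CCOC2=O)[C@]3(O)Cc4c(C)c(Br)c(C(=O)OCC=C)n4CC(C)C3=O | intermediate
22 | carboxylic acid corresponding to 21 | O=C1C(CC2=C1CCOC2=O)[C@]3(O)Cc4c(C)c(Br)c(C(=O)O)n4CC(C)C3=O | intermediate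
23 | 2,5-endoperoxide of pyrrole acid 22, peroxide bridge on the face syn to the tertiary hydroxyl | O=C1C(CC2=C1CCOC2=O)[C@]3(O)CC45OOC(C(=O)O)(C(Br)=C4C)N5CC(C)C3=O | intermediate
24 | bicyclic 5-hydroxy-3-pyrrolin-2-one (rings E and F) with 3-bromo and 4-methyl groups, both carbinol carbons as in the target (hydroxyls cis on ring F), mixture at the C-methyl carbon | O=C1C(CC2=C1CCOC2=O)[C@]3(O)C[C@@]4(O)N(CC(C)C3=O)C(=O)C(Br)=C4C | intermediate
25 | 3-vinyl analogue of 24 (substrate of the key step) | O=C1C(CC2=C1CCOC2=O)[C@]3(O)C[C@@]4(O)N(CC(C)C3=O)C(=O)C(C=C)=C4C | intermediate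
26 | persilylated 25: 2-silyloxy-6-alkoxy-6-silyloxyfulvene (rings A and B), both tertiary alcohols as TBS ethers, azepanone as TBS enol ether | CC(C)(C)[Si](C)(C)OC1=C2CCOC(O[Si](C)(C)C(C)(C)C)=C2C=C1[C@]3(O[Si](C)(C)C(C)(C)C)C[C@@]4(O[Si](C)(C)C(C)(C)C)N(CC(C)=C3O[Si](C)(C)C(C)(C)C)C(=O)C(C=C)=C4C | intermediate
27 | [6+4] cycloadduct: rings C and D closed, silyl ketal carbon and ring CH still sp3 (transient centres), quaternary methyl carbon as in the target | CC(C)(C)[Si](C)(C)OC1C2CCOC3(O[Si](C)(C)C(C)(C)C)C=2C2C=1[C@]1(O[Si](C)(C)C(C)(C)C)C[C@@]4(O[Si](C)(C)C(C)(C)C)N(C(=O)C(=CC3)[C@@]24C)CC(C)=C1O[Si](C)(C)C(C)(C)C | intermediate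
28 | hexacyclic 2-silyloxyfulvene with α-alkylidene lactam, two tertiary TBS ethers and the azepanone TBS enol ether; carbinol, carbinolamine and quaternary carbons as in the target | CC(C)(C)[Si](C)(C)OC1=C2CCOC3=C2C2=C1[C@]1(O[Si](C)(C)C(C)(C)C)C[C@@]4(O[Si](C)(C)C(C)(C)C)N(C(=O)C(=CC3)[C@@]24C)CC(C)=C1O[Si](C)(C)C(C)(C)C | intermediate
29 | 28 with the alkylidene lactam reduced, ring-fusion H cis to the angular methyl | CC(C)(C)[Si](C)(C)OC1=C2CCOC3=C2C2=C1[C@]1(O[Si](C)(C)C(C)(C)C)C[C@@]4(O[Si](C)(C)C(C)(C)C)N(C(=O)[C@@H](CC3)[C@@]24C)CC(C)=C1O[Si](C)(C)C(C)(C)C | intermediate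
30 | tertiary amine from reduction of the lactam of 29 | CC(C)(C)[Si](C)(C)OC1=C2CCOC3=C2C2=C1[C@]1(O[Si](C)(C)C(C)(C)C)C[C@@]4(O[Si](C)(C)C(C)(C)C)N(C[C@@H](CC3)[C@@]24C)CC(C)=C1O[Si](C)(C)C(C)(C)C | intermediate
31 | fully desilylated amino diol ketone, drawn as the hydroxyfulvene (enol of the cyclopentenone tautomer), mixture at the C-methyl carbon | OC1=C2CCOC3=C2C2=C1[C@]1(O)C[C@@]4(O)N(C[C@@H](CC3)[C@@]24C)CC(C)C1=O | intermediate
32 | 31 as the single C-methyl epimer of the target (deacetyl target, drawn as the hydroxyfulvene) | OC1=C2CCOC3=C2C2=C1[C@]1(O)C[C@@]4(O)N(C[C@@H](CC3)[C@@]24C)C[C@@H](C)C1=O | intermediate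
33 | CNP0309418.1 | CC(=O)OC1=C2CCOC3=C2C2=C1[C@]1(O)C[C@@]4(O)N(C[C@@H](CC3)[C@@]24C)C[C@@H](C)C1=O | target

**Count**

Total steps: 21. Longest linear sequence: 18 (steps 1–4, 7–9, 11–21).

**Steps most likely to fail**

Step 17. What may go wrong: silylation of the cyclopentadienyl lactone on carbon instead of oxygen, a [4+2] or α-carbon closure outrunning the [6+4] mode, or failure of the fully substituted diene terminus to reach the s-cis geometry. The fallback is a stepwise ionic annulation that makes ring D first. From 25, catalytic Cs2CO3 in MeCN deprotonates the vinylogous 1,3-dicarbonyl of rings A and B, and the dienolate closes ring D by intramolecular Michael addition to the β-carbon of the unsaturated lactam; after proton transfer this should give the ethylidene lactam pentacycle F1. Persilylation (TBSOTf, Et3N) converts it into the fulvene that also carries the lactam as a silyl dienyl ketene N,O-acetal F2. Catalytic Tf2NH at −40 °C then closes ring C by a vinylogous Mukaiyama-type attack of the terminal CH2 on the protonated fulvene. This gives ketal 27, which loses silanol, and the route is rejoined at 28.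

Step 7. What may go wrong: reversal of the tertiary aldolate, base-induced β-elimination that opens the new epoxide next to the enolizable ring ketone, or erosion of the Felkin–Anh facial selectivity. The fallback uses a Lewis-acid aldol and closes the epoxide without base. From 8, kinetic silylation (LiN(iPr)2, Me3SiCl, −78 °C) gives the trimethylsilyl dienol ether F3. This is added to ketone 11 in a TiCl4-mediated Mukaiyama aldol reaction at −78 °C to give the chlorohydrin F4, in the same Felkin–Anh sense because the silyloxy group does not chelate. Ag2O in CH2Cl2 then closes the epoxide by halide abstraction, and the route is rejoined at 13.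

Step 11. What may go wrong: slow intermolecular alkylation of the ester-deactivated pyrrole at a neopentyl-type carbon, so that acid-induced rearrangement of the epoxy ketone takes over. The fallback attaches the pyrrole through nitrogen first and then closes the C–C bond intramolecularly. From 15, α-methylenation ((CH2O)n, iPr2NH·CF3CO2H) gives the epoxy isopropenyl ketone F5. K2CO3-mediated aza-Michael addition of pyrrole ester 17 gives the N-alkylated pyrrole F6. Sc(OTf)3 then closes ring F by intramolecular Friedel–Crafts opening of the epoxide at its CH2 terminus by the only free α-position, giving the debromo bicyclic pyrrole F7. Bromination with NBS at the remaining pyrrole position leads back to 21.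

**Further compounds**

F1 | step 17 | Michael adduct of 25: ring D closed, keto-lactone retained, lactam as conjugated ethylidene lactam | O=C1C2=C(C(=O)OCC2)C2C1[C@]1(O)C[C@@]4(O)N(C(=O)C(=CC)[C@@]24C)CC(C)C1=O
F2 | step 17 | persilylated F1: ketene-acetal fulvene with ring D closed, lactam as silyl dienyl ketene N,O-acetal | CC(C)(C)[Si](C)(C)OC1=C2CCOC(O[Si](C)(C)C(C)(C)C)=C2C2=C1[C@]1(O[Si](C)(C)C(C)(C)C)C[C@@]4(O[Si](C)(C)C(C)(C)C)N(C(O[Si](C)(C)C(C)(C)C)=C(C=C)[C@@]24C)CC(C)=C1O[Si](C)(C)C(C)(C)C
F3 | step 7 | 5-(trimethylsilyloxy)-4,7-dihydro-3H-cyclopenta[c]pyran-1-one (kinetic silyl dienol ether of 8) | C[Si](C)(C)OC1=CCC2=C1CCOC2=O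
F4 | step 7 | chlorohydrin (neutral form of aldolate 12) | O=C1C(CC2=C1CCOC2=O)[C@](O)(CCl)[C@@H](O[Si](C)(C)C(C)(C)C)CC
F5 | step 11 | epoxy isopropenyl ketone | O=C1C(CC2=C1CCOC2=O)[C@]3(CO3)C(=O)C(C)=C
F6 | step 11 | N-alkylated pyrrole ester with intact epoxide | O=C1C(CC2=C1CCOC2=O)[C@]3(CO3)C(=O)C(C)Cn4cc(C)cc4C(=O)OCC=C
F7 | step 11 | debromo analogue of 21 | O=C1C(CC2=C1CCOC2=O)[C@]3(O)Cc4c(C)cc(C(=O)OCC=C)n4CC(C)C3=O
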